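## The problem

The target **29** is a 6,7-seco-ent-kauranoid: ring A is spiro-linked at C10 to a δ-lactone (C20–O–C7), the lactone is cis-fused through C8–C9 to ring C, and ring C with the C15–C16 bridge forms a bicyclo[3.2.1]octane carrying an α-methylene ketone. There are seven stereocentres (C4, C5, C8, C9, C10, C11, C13). Three are quaternary (C4, C8, C10), and C9 is a methine wedged between two of them, so the C8–C9–C10 array is the most congested part to assemble. The centres can be chained: C5 can direct C4 and C10, C10 plus a chiral reagent can fix C9, C9 can direct C8, C13 is dictated by the bicycle, and the equatorial C11 hydroxyl (cis to C10, trans to H9) is the thermodynamic epimer. The exocyclic enone is a Michael acceptor and must appear last. The lactone can transacylate to a neighbouring hydroxyl (C11), and C9 becomes epimerisable whenever C11 is a ketone. The feature that makes the key step possible is that the C13–C16 bond of ring D lies next to C12, which is α to the C11 oxygen. An isomeric bicyclo[2.2.2]octan-11-one with C16 on C12 and a radical at C13 can therefore relax to the bicyclo[3.2.1]octane. In that isomer the oxygens at C11 and C13 flank the bridgehead C12, which is the pattern of a 1,3-diketone.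

## Retrosynthesis

**29 ⇐ 25 (no C–C bond cut).** The enone, the C11 carbinol and the free primary alcohols are adjusted last. C15 is oxidised through the C16=C17 alkene (26 → 27), and the alcohol is taken to the ketone only in the final step, on the unprotected tetraol 28. The C11 ketone of 25 is reduced under equilibrating conditions to 26. This keeps the Michael acceptor away from hydride, base and fluoride. The forward steps need only chemoselectivity (allylic versus saturated alcohols).

**25 ⇐ 24 (cut C13–C16, restore C12–C16).** A 1,2-vinyl shift of a homoallyl radical links bicyclo[3.2.1]octanone 25 to the bicyclo[2.2.2]octanone xanthate 24. Cutting here rather than at C8–C15 or C13–C14 leaves a precursor whose bridgehead C12 sits between two oxygenated carbons. The forward reaction must rearrange faster than it is reduced and must open the cyclopropane toward C12; the C11 ketone provides that.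

**24 ⇐ 22 ⇐ 21 (cut C12–C16).** Xanthate 24 comes from dione 22 by reduction of the less hindered C13 carbonyl. Dione 22 is opened at C12–C16 to the monocyclic 1,3-diketone 21 with a propargyl group on C8 (Conia-ene reaction). A Diels–Alder entry with a ring C silyloxydiene and an allene equivalent was weighed against this cut. It would leave C11 as an unactivated methylene and would have to form the C8 quaternary centre at a fully substituted diene terminus next to the neopentyl C9. The dione cut supplies both oxygens and the exocyclic methylene at once.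

**21 ⇐ 18 ⇐ 17 ⇐ 16 (cut C8–C15, then C11–C12).** The quaternary C8 is made by propargylation of the ring-fusion enolate of the cis-fused lactone 17; the cis-fusion preference and screening by ring A set its configuration. Ring C of 17 is opened at C11–C12 to the aldehyde allylsilane 16 (Hosomi–Sakurai closure). The exocyclic methylene produced at C13 serves as a masked ketone during the enolate step. Doing the ring closure before the quaternisation makes C8 a matter of ring-fusion geometry and not of acyclic control.

**16 ⇐ 14 ⇐ 12 + 2 (cut C9–C10 and C8–C14).** The most hindered bond, C9–C10, is made while C9 is still part of a flat butenolide. The enolate of aldehyde 12 adds to the chiral butenolide 2, and the lactone enolate is alkylated in the same flask to give 14. The butenolide delivers C7, C8, C9 and C11 with C11 already at the aldehyde level; its acetal centre fixes C9, and ring A fixes C10. Reduction of C20 and a lactone exchange (15 → 16) then give the 7,20-lactone and free the C11 aldehyde.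

**12 ⇐ 5 ⇐ 4 ⇐ 1 + 2 (cut C4–C18, C10–C1 and C4–C5).** The C4/C5 relationship (C18 trans to C6, methyl cis) cannot be set by sterics on a monocyclic ring, since methyl and CH2OR are too alike. It is therefore taken from a cis-fused bicycle: vinyl adds to enone 4 on the convex face, trans to C6. Enone 4 is the annulation product of the vinylogous ester 1 and a second molecule of 2 of the same configuration, which supplies C5, C6, C10 and C20 and the absolute configuration. The precursors are two commercial compounds.

## Roads not taken

**Alternative 1:** The cut is at C5–C10 and C8–C9, with a temporary carbocyclic ring B opened later at C6=C7 by ozonolysis. In the forward step a tethered diene (C5=C6–C7=C8) adds to an enoate (C9=C10) on heating or with Me2AlCl, giving A1 with ring A closed.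
- Merits: one step builds ring A, both bonds of the C8–C9–C10 array and four stereocentres. Cleavage of C6=C7 later gives C6 and C7 at useful oxidation levels.
- Weak points: the diene terminus C8 is doubly substituted (one group is forced inside) and the dienophile carbon C10 is fully substituted, so two quaternary centres form in one hindered cycloaddition. Facial control rests on the remote C4 centre. A1 has no oxygen at C11, and its ozonolysis must distinguish C6=C7 from an allyl group and a silylalkyne. Rings C and D are still missing.
- Comparison: A1 reaches the C8/C9/C10 array in fewer operations than steps 9–13 of the chosen plan, and that advantage is real. The chosen plan sets against it separate steps with a clear control element for each of these centres, C11 oxygen from the start, and no late differentiation of three π systems.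

**Alternative 2:** The cut is at C8–C9 and C10–C20. Irradiation near 300 nm of a dioxinone (C7, C8, C20), tethered through C14–C13–C12–C11 to the exocyclic C9=C10 alkene of ring A, gives the cyclobutane A2 with ring C closed; fragmentation of the cyclobutane would follow.
- Merits: the two quaternary centres C8 and C10 form in an excited-state step that is little affected by crowding. The lactone carbons arrive with the chromophore, and C11 is oxygenated.
- Weak points: the straight-versus-crossed regiochemistry and the face of the exocyclic alkene depend only on the C5 substituent and the tether. C9 is set in the same step. The fragmentation must deliver the C20–O/C7 lactone connectivity. Ring D and C17 still have to be built from the ester side chain on C13.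
- Comparison: for the hindered bonds this route is as direct as the chosen one or more so. The chosen plan offers thermal steps with predictable face selectivity, and it introduces C15–C17 as one propargyl unit.

**Alternative 3:** The cut is at C9–C11 and C8–C15. SmI2 reduces a C11 aldehyde to a ketyl that adds to C9 of an unsaturated lactone (ring C), and the samarium enolate at C8 then acylates a C15 ester (ring D), giving A3.
- Merits: rings C and D, the C11 hydroxyl and the C15 ketone arise in one step.
- Weak points: A3 lacks C17, so C16 must be methylenated next to a bridgehead with the C11 hydroxyl present. C8, C9, C11 and C13 all depend on one cascade and its chelated transition state. The enolate acylation must outrun protonation.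
- Comparison: this route is probably shorter than the chosen one, because it needs no bicyclo[2.2.2]octane detour and no late allylic oxidation. The chosen plan sets against it stepwise, checkable control at C8 and C9, the exocyclic methylene carried in from the alkyne, and a tin hydride step under neutral conditions whose selectivity depends on radical stability and not on cascade timing.

Key step: step 19

Remark on the chemistry: positions carry ent-kaurane numbers. Centres that are later oxidised, enolised or turned into a radical (C10 in 4–12, C8 in 14–17, C11 in 17–20, C13 in 23 and 24, C15 in 27 and 28) are drawn as the epimer expected to predominate; their configuration does not affect the outcome.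

## Steps

Step 1
Reactants: 1 (E)-4-methoxypent-3-en-2-one; 2 (5S)-5-[(1S,2R,5S)-2-isopropyl-5-methylcyclohexyloxy]furan-2(5H)-one (d-menthyl acetal)
Product: 4 cis-fused enone lactone (3S)-3-(d-menthyloxy)-7-methyl-3a,4-dihydro-2-benzofuran-1,5(3H,7aH)-dione (H5 and H10 cis; ring A bonds trans to the menthyloxy group), via lithium lactone enolate 3 (not isolated)
Conditions: LiN(i-Pr)2, THF, −78 °C; add 2, −78 → 0 °C; aq. HCl
Reagents that add atoms: none
Why: Kinetic α′-deprotonation of the vinylogous ester 1 gives a cross-conjugated dienolate that adds to the β-carbon of 2 (C10) anti to the menthyloxy group; the lactone enolate 3 then attacks the methoxy-bearing carbon C4 and methoxide is lost (Michael–Michael ring closure, the anionic counterpart of an alkoxy-silyloxydiene Diels–Alder reaction); the five/six ring fusion can only be cis, which fixes C5 relative to C10.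

Step 2
Reactants: 4 cis-fused enone lactone
Product: 5 C2 ketone with quaternary C4 (methyl and vinyl; vinyl trans to the C5–C6 bond)
Conditions: CH2=CHMgBr, CuBr·SMe2 (20 mol %), THF, −78 → −40 °C; aq. NH4Cl
Reagents that add atoms: vinylmagnesium bromide, C=C[Mg]Br
Why: Copper-catalysed 1,4-addition of a vinyl Grignard reagent to the β,β-disubstituted enone; the nucleophile enters on the convex face of the cis-fused bicycle, trans to the C5–C6 bond, so the vinyl group (future C18) is trans and the methyl group (C19) cis to C6.

Step 3
Reactants: 5 C2 ketone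
Product: 7 C2-deoxygenated cis-fused lactone acetal, via tosylhydrazone 6 (not isolated)
Conditions: TsNHNH2, EtOH, 60 °C; evaporate; catecholborane, CHCl3, 0 °C; then NaOAc·3H2O, 60 °C
Reagents that add atoms: none
Why: Reductive deoxygenation of an unhindered ketone through its tosylhydrazone (hydroboration of C=N, loss of sulfinate, extrusion of N2 from the diazene); the acylal lactone and the terminal alkene are not attacked by catecholborane at 0 °C.

Step 4
Reactants: 7 C2-deoxygenated lactone acetal
Product: 8 methyl 2-(dimethoxymethyl)-6-methyl-6-vinylcyclohexane-1-carboxylate (ester and acetal carbon cis; vinyl trans to the ester)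
Conditions: HC(OMe)3, MeOH, H2SO4 (cat.), 50 °C
Reagents that add atoms: methanol, CO; trimethyl orthoformate, COC(OC)OC
Why: Acid-catalysed methanolysis of the cyclic acylal (pseudo-ester) to the open methyl ester dimethyl acetal, driven by excess methanol with orthoformate as water scavenger; the auxiliary leaves as menthol, and C5 is not enolised under acid.

Step 5
Reactants: 8 vinyl ester acetal
Product: 9 methyl 2-(dimethoxymethyl)-6-formyl-6-methylcyclohexane-1-carboxylate
Conditions: O3, CH2Cl2, −78 °C; Me2S
Reagents that add atoms: ozone, [O-][O+]=O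
Why: Ozonolysis of the only alkene with reductive work-up shortens the vinyl group to the C18 aldehyde, which cannot epimerise because C4 is quaternary.

Step 6
Reactants: 9 aldehyde ester acetal
Product: 10 [3-(dimethoxymethyl)-1-methylcyclohexane-1,2-diyl]dimethanol (the two hydroxymethyl groups trans)
Conditions: LiAlH4, THF, 0 °C
Reagents that add atoms: none
Why: LiAlH4 reduces aldehyde and ester to the C18 and C6 primary alcohols; the dimethyl acetal masking C20 is inert to hydride.

Step 7
Reactants: 10 diol acetal
Product: 11 bis(tert-butyldiphenylsilyl) ether of 10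
Conditions: t-BuPh2SiCl, imidazole, DMAP (cat.), DMF, 40 °C
Reagents that add atoms: tert-butyl(chloro)diphenylsilane, CC(C)(C)[Si](Cl)(c1ccccc1)c1ccccc1
Why: Silylation of both primary alcohols; the tert-butyldiphenylsilyl group is chosen because it survives the acidic and strongly basic steps that follow.

Step 8
Reactants: 11 bis-silyl ether acetal
Product: 12 2,3-bis[(tert-butyldiphenylsilyl)oxymethyl]-3-methylcyclohexane-1-carbaldehyde (silyloxymethyl groups trans; C10–H as formed)
Conditions: PPTS, acetone/H2O (10:1), 50 °C
Reagents that add atoms: water, O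
Why: Mild acid hydrolysis of the dimethyl acetal frees the C20 aldehyde without cleaving the silyl ethers; C10 may epimerise but is enolised in the next step.

Step 9
Reactants: 12 ring A aldehyde; 2 (5S)-5-(d-menthyloxy)furan-2(5H)-one
Product: 14 trans,trans-trisubstituted butyrolactone (C8 2-(trimethylsilylmethyl)allyl; C9 bonded to quaternary C10 bearing the C20 formyl group; C11 menthyl acetal), via potassium lactone enolate 13 (not isolated)
Conditions: KN(SiMe3)2, THF, −78 °C; 2, −78 °C; then [2-(chloromethyl)allyl]trimethylsilane, Bu4NI (cat.), DMPU, −78 → −20 °C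
Reagents that add atoms: [2-(chloromethyl)allyl]trimethylsilane, C=C(CCl)C[Si](C)(C)C
Why: Michael addition of the potassium enolate of an α-branched aldehyde to a 5-alkoxybutenolide with in situ alkylation of the lactone enolate (tandem conjugate addition–alkylation); C10 is attacked along the equatorial direction because the axial face is blocked by the 1,3-diaxial C19 methyl, so C9 ends trans to C6; the butenolide reacts on the face opposite its menthyloxy group, which fixes C9; the allyl halide enters C8 trans to the C9 substituent.

Step 10
Reactants: 14 aldehyde lactone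
Product: 15 C20 primary alcohol (acylal lactone intact)
Conditions: NaBH4, CeCl3·7H2O, MeOH/THF, −40 °C; AcOH quench
Reagents that add atoms: none
Why: Luche-type reduction of the neopentyl aldehyde at low temperature; the acylal lactone, allylsilane and silyl ethers are inert, and the buffered medium keeps the new alcohol from transacylating before isolation.

Step 11
Reactants: 15 C20 alcohol
Product: 16 spiro δ-lactone aldehyde (C7–O–C20 lactone; C9 formyl = C11; C8 2-(trimethylsilylmethyl)allyl cis to the formyl group)
Conditions: DBU, PhMe, 40 °C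
Reagents that add atoms: none
Why: Base-catalysed acyl transfer: the C20 hydroxyl attacks the activated acylal carbonyl C7 through a six-membered transition state, and the expelled menthyl hemiacetal collapses to the C11 aldehyde and menthol, which makes the exchange irreversible; any epimerisation at C9 leads to the isomer drawn (formyl and C5 both equatorial on the lactone), and C8 is erased in step 13.

Step 12
Reactants: 16 δ-lactone aldehyde allylsilane
Product: 17 lactone-fused ring C trimethylsilyl ether (C11 OSiMe3; C13 exocyclic methylene; C8–H and C9–H cis)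
Conditions: Me3SiOTf (10 mol %), CH2Cl2, −78 °C
Reagents that add atoms: none
Why: Intramolecular Hosomi–Sakurai reaction: the silyl-activated aldehyde is attacked by the terminal carbon of the allylsilane in a six-membered chair-like closure, and the Me3Si group released ends on the new oxygen (catalyst turnover); ring C forms cis-fused to the lactone, the exocyclic methylene masks the C13 ketone, and the C11 carbinol configuration is immaterial.

Step 13
Reactants: 17 cis-fused lactone silyl ether
Product: 18 C8-propargylated lactone (C15 cis to H9)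
Conditions: LiN(i-Pr)2, THF, −78 °C; propargyl bromide, DMPU, −78 → −30 °C
Reagents that add atoms: 3-bromoprop-1-yne, C#CCBr
Why: Alkylation of the ring-fusion lactone enolate creates the C8 quaternary centre; the electrophile enters cis to H9, the usual outcome for angular alkylation of cis-fused bicyclic lactone enolates, and the other face is screened by C1 of ring A (1,3-diaxial to C8) and by C11–C12, so C15 ends trans to C11 as in the target.

Step 14
Reactants: 18 propargylated methylene compound
Product: 20 C11 hydroxy C13 ketone, via C13 ketone trimethylsilyl ether 19 (not isolated)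
Conditions: O3, CH2Cl2/MeOH, −78 °C; Me2S; then citric acid, MeOH, 23 °C
Reagents that add atoms: ozone, [O-][O+]=O
Why: Ozone cleaves the 1,1-disubstituted alkene much faster than the terminal alkyne, giving the C13 ketone; mild acidic methanolysis in the work-up removes the labile trimethylsilyl ether and leaves the silyl ethers on C6 and C18.

Step 15
Reactants: 20 β-hydroxy ketone
Product: 21 lactone-fused cyclohexane-1,3-dione (C11 and C13 carbonyls; propargyl on C8)
Conditions: Dess–Martin periodinane, NaHCO3, CH2Cl2, 0 → 23 °C
Reagents that add atoms: none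
Why: Dess–Martin oxidation of the β-hydroxy ketone gives the 1,3-diketone, in which C12 is the only doubly activated carbon.

Step 16
Reactants: 21 1,3-diketone alkyne
Product: 22 bicyclo[2.2.2]octane-11,13-dione with C16 exocyclic methylene
Conditions: Ph3PAuCl (5 mol %), AgOTf (5 mol %), CH2Cl2, 23 °C
Reagents that add atoms: none
Why: Gold-catalysed Conia-ene reaction: the enol of the 1,3-diketone attacks the gold-activated alkyne at C16 (6-exo-dig) and protodeauration leaves the exocyclic methylene; O-attack is excluded because it would need a bridgehead enol ether double bond (Bredt's rule), and the bridgehead C12 can have only one configuration.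

Step 17
Reactants: 22 bicyclic β-diketone
Product: 23 13-hydroxybicyclo[2.2.2]octan-11-one (hydroxyl on the side of the C9–C11 bridge)
Conditions: NaBH4, CeCl3·7H2O, MeOH/THF, −78 °C
Reagents that add atoms: none
Why: Luche reduction of the less hindered carbonyl of a non-enolisable β-diketone: at C11 one face is shielded by the C10 substituent on C9 and attack on the other would eclipse the new oxygen with C10, whereas C13 is open on the side of the methylene bridge; CeCl3 and low temperature suppress retro-Claisen opening, and the C13 configuration is lost in step 19.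

Step 18
Reactants: 23 hydroxy ketone
Product: 24 C13 O-alkyl S-methyl xanthate of the bicyclo[2.2.2]octan-11-one (C16 methylene on C12)
Conditions: NaN(SiMe3)2, THF, −78 °C; CS2; then MeI
Reagents that add atoms: carbon disulfide, S=C=S; iodomethane, CI
Why: Xanthate formation (alkoxide, CS2, MeI) at −78 °C, where capture of the alkoxide by CS2 outruns retro-aldol opening of the β-hydroxy ketone.

Step 19
Reactants: 24 bicyclo[2.2.2]octanone xanthate
Product: 25 11-oxo-16-methylene bicyclo[3.2.1]octane lactone (C15 as CH2)
Conditions: Bu3SnH (syringe pump), AIBN (cat.), PhH, 80 °C, high dilution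
Reagents that add atoms: none
Why: Barton–McCombie fragmentation of the xanthate by Bu3Sn• gives the secondary C13 radical, which adds 3-exo-trig to C16 of the neighbouring exocyclic alkene; the cyclopropylcarbinyl radical reopens by cleaving C12–C16, so the alkenyl unit moves from C12 to C13 (homoallyl–homoallyl radical rearrangement, a 1,2-vinyl shift, the known way from bicyclo[2.2.2]octanes to bicyclo[3.2.1]octanes). The five-membered ring D (C8, C14, C13, C16, C15) is closed by this 3-exo-trig cyclisation followed by opening of the three-membered ring, while the six-membered ring through C12 is opened. The only new stereocentre, C13, is a bridgehead fixed by the framework: the shift is suprafacial and C16 stays on the face to which it was held through C12 and C15. The selectivity needed is the direction of cyclopropane opening: cleavage of C12–C16 gives a radical stabilised by the C11 carbonyl in a less strained skeleton, whereas cleavage of C13–C16 only returns the unstabilised secondary radical. Rearrangement must also outrun hydrogen transfer to the first radical, which slow addition of Bu3SnH at high dilution secures. Hydrogen transfer to C12 then gives 25, and C9 next to the ketone is untouched under these neutral conditions.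

Step 20
Reactants: 25 bicyclo[3.2.1]octan-11-one
Product: 26 C11 alcohol (hydroxyl equatorial, cis to C10 and trans to H9)
Conditions: SmI2, THF, i-PrOH, 23 °C
Reagents that add atoms: none
Why: Single-electron reduction of the ketone under protic, equilibrating conditions should give the more stable equatorial (exo) alcohol, because an axial C11 substituent would point into the C15–C16 bridge; without water the δ-lactone is not reduced by SmI2.

Step 21
Reactants: 26 C11 alcohol
Product: 27 11,15-diol (C15 hydroxyl allylic; exo face expected)
Conditions: SeO2 (0.3 equiv), t-BuOOH, CH2Cl2, 23 °C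
Reagents that add atoms: tert-butyl hydroperoxide, CC(C)(C)OO; selenium dioxide, O=[Se]=O
Why: SeO2-mediated allylic hydroxylation (ene reaction, then [2,3]-sigmatropic shift); C15 is the only allylic position that can react, since abstraction of H13 would need a bridgehead alkene.

Step 22
Reactants: 27 bis-silyl 11,15-diol
Product: 28 6,11,15,18-tetraol
Conditions: HF·pyridine, THF/pyridine, 0 → 40 °C
Reagents that add atoms: none
Why: Fluoride cleavage of both silyl ethers under non-basic conditions, done before the enone exists so that the Michael acceptor never meets fluoride.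

Step 23
Reactants: 28 tetraol
Product: 29 target compound CNP0152458.1
Conditions: MnO2, acetone, 23 °C
Reagents that add atoms: none
Why: MnO2 oxidises only the allylic C15 alcohol and leaves the primary C6 and C18 and the secondary C11 hydroxyls, so the α-methylene ketone appears in the last step.

## Compound list

1 | (E)-4-methoxypent-3-en-2-one | CO/C(C)=C/C(C)=O | starting material
2 | (5S)-5-[(1S,2R,5S)-2-isopropyl-5-methylcyclohexyloxy]furan-2(5H)-one | O=C1C=C[C@@H](O[C@H]2C[C@@H](C)CC[C@@H]2C(C)C)O1 | starting material
3 | lithium lactone enolate of the Michael adduct of 1 and 2 | [Li+].[O-]C1=C[C@H](CC(=O)/C=C(\C)OC)[C@@H](O[C@H]2C[C@@H](C)CC[C@@H]2C(C)C)O1 | intermediate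
4 | cis-fused enone lactone, (3S)-3-(d-menthyloxy)-7-methyl-3a,4-dihydro-2-benzofuran-1,5(3H,7aH)-dione | [C@H]12CC(=O)C=C(C)[C@H]1C(=O)O[C@@H]2O[C@H]1C[C@@H](C)CC[C@@H]1C(C)C | intermediate
5 | C2 ketone with C4 methyl and vinyl (vinyl trans to C6) | [C@H]12CC(=O)C[C@](C)(C=C)[C@H]1C(=O)O[C@@H]2O[C@H]1C[C@@H](C)CC[C@@H]1C(C)C | intermediate
6 | tosylhydrazone of 5 | [C@H]12CC(=NNS(=O)(=O)c3ccc(C)cc3)C[C@](C)(C=C)[C@H]1C(=O)O[C@@H]2O[C@H]1C[C@@H](C)CC[C@@H]1C(C)C | intermediate
7 | C2-deoxygenated cis-fused lactone acetal | [C@H]12CCC[C@](C)(C=C)[C@H]1C(=O)O[C@@H]2O[C@H]1C[C@@H](C)CC[C@@H]1C(C)C | intermediate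
8 | methyl 2-(dimethoxymethyl)-6-methyl-6-vinylcyclohexane-1-carboxylate | [C@@H]1(CCC[C@](C)(C=C)[C@H]1C(=O)OC)C(OC)OC | intermediate
9 | methyl 2-(dimethoxymethyl)-6-formyl-6-methylcyclohexane-1-carboxylate | [C@@H]1(CCC[C@](C)(C=O)[C@H]1C(=O)OC)C(OC)OC | intermediate
10 | [3-(dimethoxymethyl)-1-methylcyclohexane-1,2-diyl]dimethanol | [C@@H]1(CCC[C@](C)(CO)[C@H]1CO)C(OC)OC | intermediate
11 | bis(tert-butyldiphenylsilyl) ether of 10 | [C@@H]1(CCC[C@](C)(CO[Si](c4ccccc4)(c4ccccc4)C(C)(C)C)[C@H]1CO[Si](c4ccccc4)(c4ccccc4)C(C)(C)C)C(OC)OC | intermediate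
12 | 2,3-bis[(tert-butyldiphenylsilyl)oxymethyl]-3-methylcyclohexane-1-carbaldehyde | [C@@H]1(CCC[C@](C)(CO[Si](c4ccccc4)(c4ccccc4)C(C)(C)C)[C@H]1CO[Si](c4ccccc4)(c4ccccc4)C(C)(C)C)C=O | intermediate
13 | potassium lactone enolate of the Michael adduct of 12 and 2 | [K+].[O-]C1=C[C@H]([C@@]2(CCC[C@](C)(CO[Si](c4ccccc4)(c4ccccc4)C(C)(C)C)[C@H]2CO[Si](c4ccccc4)(c4ccccc4)C(C)(C)C)C=O)[C@@H](O[C@H]2C[C@@H](C)CC[C@@H]2C(C)C)O1 | intermediate
14 | trans,trans-butyrolactone with C8 2-(trimethylsilylmethyl)allyl, C10 formyl and C11 menthyl acetal | O=C1O[C@H](O[C@H]2C[C@@H](C)CC[C@@H]2C(C)C)[C@H]([C@@H]1CC(=C)C[Si](C)(C)C)[C@@]1(CCC[C@](C)(CO[Si](c4ccccc4)(c4ccccc4)C(C)(C)C)[C@H]1CO[Si](c4ccccc4)(c4ccccc4)C(C)(C)C)C=O | intermediate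
15 | C20 alcohol of 14 | O=C1O[C@H](O[C@H]2C[C@@H](C)CC[C@@H]2C(C)C)[C@H]([C@@H]1CC(=C)C[Si](C)(C)C)[C@@]1(CCC[C@](C)(CO[Si](c4ccccc4)(c4ccccc4)C(C)(C)C)[C@H]1CO[Si](c4ccccc4)(c4ccccc4)C(C)(C)C)CO | intermediate
16 | spiro δ-lactone with C9 formyl and C8 2-(trimethylsilylmethyl)allyl | O=C[C@H]1[C@@]2(CCC[C@](C)(CO[Si](c4ccccc4)(c4ccccc4)C(C)(C)C)[C@H]2CO[Si](c4ccccc4)(c4ccccc4)C(C)(C)C)COC(=O)[C@H]1CC(=C)C[Si](C)(C)C | intermediate
17 | cis-fused lactone with ring C, C11 OSiMe3 and C13 methylene | C=C1C[C@@H](O[Si](C)(C)C)[C@H]2[C@@]3(CCC[C@](C)(CO[Si](c4ccccc4)(c4ccccc4)C(C)(C)C)[C@H]3CO[Si](c4ccccc4)(c4ccccc4)C(C)(C)C)COC(=O)[C@H]2C1 | intermediate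
18 | C8-propargylated 17 | C=C1C[C@@H](O[Si](C)(C)C)[C@H]2[C@@]3(CCC[C@](C)(CO[Si](c4ccccc4)(c4ccccc4)C(C)(C)C)[C@H]3CO[Si](c4ccccc4)(c4ccccc4)C(C)(C)C)COC(=O)[C@@]2(CC#C)C1 | intermediate
19 | C13 ketone with C11 OSiMe3 | O=C1C[C@@H](O[Si](C)(C)C)[C@H]2[C@@]3(CCC[C@](C)(CO[Si](c4ccccc4)(c4ccccc4)C(C)(C)C)[C@H]3CO[Si](c4ccccc4)(c4ccccc4)C(C)(C)C)COC(=O)[C@@]2(CC#C)C1 | intermediate
20 | C11 hydroxy C13 ketone | O=C1C[C@@H](O)[C@H]2[C@@]3(CCC[C@](C)(CO[Si](c4ccccc4)(c4ccccc4)C(C)(C)C)[C@H]3CO[Si](c4ccccc4)(c4ccccc4)C(C)(C)C)COC(=O)[C@@]2(CC#C)C1 | intermediate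
21 | lactone-fused cyclohexane-1,3-dione with C8 propargyl | O=C1CC(=O)[C@H]2[C@@]3(CCC[C@](C)(CO[Si](c4ccccc4)(c4ccccc4)C(C)(C)C)[C@H]3CO[Si](c4ccccc4)(c4ccccc4)C(C)(C)C)COC(=O)[C@@]2(CC#C)C1 | intermediate
22 | bicyclo[2.2.2]octane-11,13-dione with C16 methylene | C=C1C[C@]23CC(=O)[C@H]1C(=O)[C@H]2[C@@]1(CCC[C@](C)(CO[Si](c4ccccc4)(c4ccccc4)C(C)(C)C)[C@H]1CO[Si](c4ccccc4)(c4ccccc4)C(C)(C)C)COC3=O | intermediate
23 | 13-hydroxybicyclo[2.2.2]octan-11-one | C=C1C[C@]23C[C@@H](O)[C@H]1C(=O)[C@H]2[C@@]1(CCC[C@](C)(CO[Si](c4ccccc4)(c4ccccc4)C(C)(C)C)[C@H]1CO[Si](c4ccccc4)(c4ccccc4)C(C)(C)C)COC3=O | intermediate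
24 | C13 S-methyl xanthate of the bicyclo[2.2.2]octan-11-one | C=C1C[C@]23C[C@@H](OC(=S)SC)[C@H]1C(=O)[C@H]2[C@@]1(CCC[C@](C)(CO[Si](c4ccccc4)(c4ccccc4)C(C)(C)C)[C@H]1CO[Si](c4ccccc4)(c4ccccc4)C(C)(C)C)COC3=O | intermediate
25 | 11-oxo-16-methylene bicyclo[3.2.1]octane lactone | C=C1C[C@]23C[C@H]1CC(=O)[C@H]2[C@@]1(CCC[C@](C)(CO[Si](c4ccccc4)(c4ccccc4)C(C)(C)C)[C@H]1CO[Si](c4ccccc4)(c4ccccc4)C(C)(C)C)COC3=O | intermediate
26 | C11 equatorial alcohol | C=C1C[C@]23C[C@H]1C[C@@H](O)[C@H]2[C@@]1(CCC[C@](C)(CO[Si](c4ccccc4)(c4ccccc4)C(C)(C)C)[C@H]1CO[Si](c4ccccc4)(c4ccccc4)C(C)(C)C)COC3=O | intermediate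
27 | 11,15-diol, bis-silyl ether | C=C1[C@H](O)[C@]23C[C@H]1C[C@@H](O)[C@H]2[C@@]1(CCC[C@](C)(CO[Si](c4ccccc4)(c4ccccc4)C(C)(C)C)[C@H]1CO[Si](c4ccccc4)(c4ccccc4)C(C)(C)C)COC3=O | intermediate
28 | 6,11,15,18-tetraol | C=C1[C@H](O)[C@]23C[C@H]1C[C@@H](O)[C@H]2[C@@]1(CCC[C@](C)(CO)[C@H]1CO)COC3=O | intermediate
29 | CNP0152458.1 | C=C1C(=O)[C@]23C[C@H]1C[C@@H](O)[C@H]2[C@@]1(CCC[C@](C)(CO)[C@H]1CO)COC3=O | target

## Step count and risks

Total: 23 steps. Longest linear sequence: 23 steps from 1 and 2 (both commercial; 2 is used in steps 1 and 9).

**Step 19 (key step).** The C13 radical may take hydrogen from Bu3SnH before it closes onto C16, or the cyclopropylcarbinyl radical may reopen backwards; either way the skeleton stays bicyclo[2.2.2], because the shift competes with a bimolecular reduction. Fallback from 20, returning at 25: hydroxyl-directed reduction of the C13 ketone with Me4NBH(OAc)3 gives the anti-11,13-diol F1. Xanthate formation at the less hindered C13 hydroxyl gives the mono-xanthate F2, and Dess–Martin oxidation of C11 gives the keto xanthate F3. Bu3SnH/AIBN then closes ring D directly by 5-exo-dig attack of the C13 radical on the C8 propargyl group, reaching 25 without the bicyclo[2.2.2]octane.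

**Step 1.** After the first Michael addition, proton transfer from the side-chain ketone can quench the lactone enolate, so the ring closure onto the hindered methoxy-bearing carbon may stall at the open adduct. Fallback from 1 and 2, returning at 4: 1 is converted with Me3SiCl, Et3N and ZnCl2 into the silyl dienol ether F4. A thermal (or high-pressure) Diels–Alder reaction with 2 gives the cycloadduct F5, and trifluoroacetic acid then releases the enone 4.

**Step 9.** The bond joins a fully substituted enolate carbon to the β-carbon of the butenolide. Slow or reversible addition (retro-Michael) and incomplete trapping of the lactone enolate are the likely failures. Fallback from 12, returning at 14: 12 is condensed with 1,1-dimethylhydrazine to the N,N-dimethylhydrazone F6. Its lithium aza-enolate, a smaller and more nucleophilic carbanion, is added to 2 and alkylated in the same way to give the hydrazone lactone F7, and aqueous oxalic acid then frees the aldehyde 14.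

**Step 16.** The 6-exo-dig closure needs a boat-like ring C with the propargyl group axial; slow cyclisation would leave time for alkyne hydration. Fallback from 21, returning directly at 22: oxidative radical cyclisation with Mn(OAc)3·2H2O (trivalent manganese acetate) in EtOH/AcOH. The C12 radical of the diketone adds to the alkyne and the vinyl radical takes hydrogen from the solvent; no new compound is involved.

**Step 17.** Hydride may attack both carbonyls, or an alkoxide may open the non-enolisable β-diketone by retro-Claisen cleavage. Fallback from 22, returning at 24: exhaustive reduction gives the 11,13-diol F8. The xanthate is formed at the far more accessible C13 hydroxyl to give the hydroxy xanthate F9, and Dess–Martin oxidation of the hindered C11 alcohol gives 24.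

**Step 20.** Protonation may occur from the wrong face, or equilibration may be incomplete, leaving the axial alcohol. Fallback from 25, returning at 26: NaBH4 reduction, expected to favour attack from the open face, gives the 11-epi alcohol F10. Mitsunobu inversion with 4-nitrobenzoic acid gives the 4-nitrobenzoate F11, and brief methanolysis (K2CO3, MeOH, 0 °C) gives 26.

## Further compounds

F1 | step 19 | anti-11,13-diol from 20 | O[C@@H]1C[C@@H](O)[C@H]2[C@@]3(CCC[C@](C)(CO[Si](c4ccccc4)(c4ccccc4)C(C)(C)C)[C@H]3CO[Si](c4ccccc4)(c4ccccc4)C(C)(C)C)COC(=O)[C@@]2(CC#C)C1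
F2 | step 19 | C13 mono-xanthate of F1 | CSC(=S)O[C@@H]1C[C@@H](O)[C@H]2[C@@]3(CCC[C@](C)(CO[Si](c4ccccc4)(c4ccccc4)C(C)(C)C)[C@H]3CO[Si](c4ccccc4)(c4ccccc4)C(C)(C)C)COC(=O)[C@@]2(CC#C)C1
F3 | step 19 | monocyclic 11-keto 13-xanthate with C8 propargyl | CSC(=S)O[C@@H]1CC(=O)[C@H]2[C@@]3(CCC[C@](C)(CO[Si](c4ccccc4)(c4ccccc4)C(C)(C)C)[C@H]3CO[Si](c4ccccc4)(c4ccccc4)C(C)(C)C)COC(=O)[C@@]2(CC#C)C1
F4 | step 1 | (E)-4-methoxy-2-(trimethylsilyloxy)penta-1,3-diene | CO/C(C)=C/C(=C)O[Si](C)(C)C
F5 | step 1 | Diels–Alder adduct of F4 and 2 (silyl enol ether, C4 methoxy) | [C@H]12CC(O[Si](C)(C)C)=C[C@@](C)(OC)[C@H]1C(=O)O[C@@H]2O[C@H]1C[C@@H](C)CC[C@@H]1C(C)C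
F6 | step 9 | N,N-dimethylhydrazone of 12 | [C@@H]1(CCC[C@](C)(CO[Si](c4ccccc4)(c4ccccc4)C(C)(C)C)[C@H]1CO[Si](c4ccccc4)(c4ccccc4)C(C)(C)C)/C=N/N(C)C
F7 | step 9 | N,N-dimethylhydrazone of 14 | O=C1O[C@H](O[C@H]2C[C@@H](C)CC[C@@H]2C(C)C)[C@H]([C@@H]1CC(=C)C[Si](C)(C)C)[C@@]1(CCC[C@](C)(CO[Si](c4ccccc4)(c4ccccc4)C(C)(C)C)[C@H]1CO[Si](c4ccccc4)(c4ccccc4)C(C)(C)C)/C=N/N(C)C
F0 | step 16 | none | none
F8 | step 17 | bicyclo[2.2.2]octane-11,13-diol | C=C1C[C@]23C[C@@H](O)[C@H]1[C@@H](O)[C@H]2[C@@]1(CCC[C@](C)(CO[Si](c4ccccc4)(c4ccccc4)C(C)(C)C)[C@H]1CO[Si](c4ccccc4)(c4ccccc4)C(C)(C)C)COC3=O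
F9 | step 17 | 11-hydroxy C13 xanthate | C=C1C[C@]23C[C@@H](OC(=S)SC)[C@H]1[C@@H](O)[C@H]2[C@@]1(CCC[C@](C)(CO[Si](c4ccccc4)(c4ccccc4)C(C)(C)C)[C@H]1CO[Si](c4ccccc4)(c4ccccc4)C(C)(C)C)COC3=O
F10 | step 20 | 11-epi alcohol (axial hydroxyl) | C=C1C[C@]23C[C@H]1C[C@H](O)[C@H]2[C@@]1(CCC[C@](C)(CO[Si](c4ccccc4)(c4ccccc4)C(C)(C)C)[C@H]1CO[Si](c4ccccc4)(c4ccccc4)C(C)(C)C)COC3=O
F11 | step 20 | C11 4-nitrobenzoate with the configuration of 26 | C=C1C[C@]23C[C@H]1C[C@@H](OC(=O)c5ccc(cc5)[N+](=O)[O-])[C@H]2[C@@]1(CCC[C@](C)(CO[Si](c4ccccc4)(c4ccccc4)C(C)(C)C)[C@H]1CO[Si](c4ccccc4)(c4ccccc4)C(C)(C)C)COC3=O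
A1 | alternative 1 | intramolecular Diels–Alder adduct with temporary ring B | C=CC[C@]1(C#C[Si](C)(C)C)C=C[C@@H]2[C@@](C)(CO[Si](C)(C)C(C)(C)C)CCC[C@@]2(CO[Si](C)(C)C(C)(C)C)[C@@H]1C(=O)OC
A2 | alternative 2 | cyclobutane photoadduct with spiro ring A | CC1(C)OC(=O)[C@]23C[C@H](CC(=O)OC)C[C@@H](O[Si](C)(C)C(C)(C)C)[C@H]2[C@@]4(CCC[C@](C)(CO[Si](C)(C)C(C)(C)C)[C@H]4CO[Si](C)(C)C(C)(C)C)[C@@H]3O1
A3 | alternative 3 | 11-hydroxy-15-oxo tetracycle lacking C17 | C1C(=O)[C@]23C[C@H]1C[C@@H](O)[C@H]2[C@@]1(CCC[C@](C)(CO[Si](C)(C)C(C)(C)C)[C@H]1CO[Si](C)(C)C(C)(C)C)COC3=O
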